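**Retrosynthetic overview**
1. Target ⇐ hydrogenolysis of its penta-O-benzyl ether; the cis-dihydrobenzofuran (last ring) ⇐ intramolecular Pd aryl C–O coupling (retention at carbon) of a Felkin carbinol made from an α-aryl aldehyde and an aryl Grignard reagent.
2. α-Aryl aldehyde ⇐ ozonolysis of an ortho-pentenyl phenol ⇐ aromatic Claisen rearrangement of an (R)-sec-allyl aryl ether (1,3-chirality transfer sets the benzylic centre).
3. All-cis oxolane (second ring) ⇐ Et3SiH/BF3 reduction of the hemiketal from an aryllithium and a γ-lactone (first ring).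
4. γ-Lactone ⇐ chelate-controlled Ireland–Claisen rearrangement of an (R)-allyl α-benzyloxy ester (sets the quaternary carbinol and its neighbour), then acid reduction, ozonolysis and lactol oxidation.
5. Both Claisen substrates ⇐ Mitsunobu inversion of one alcohol, (2S,3E)-1,5-bis(benzyloxy)pent-3-en-2-ol ⇐ (S)-benzyl glycidyl ether, the only chiral input. Ring order: lactone → oxolane → dihydrobenzofuran.

Assumption: the target is made exactly as the SMILES is written (aryl and CH2OH cis on the dihydrobenzofuran; aryl, CH2OH and benzyl all cis on the oxolane), and compounds 1, 3, 5, 6, 17 and 26 are bought.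

Abbreviations: Bn = benzyl; Ar = 4-(benzyloxy)-3-methoxyphenyl; Q = (2R,3R,4S)-4-(benzyloxy)-4-(Ar-methyl)-3-[(benzyloxy)methyl]oxolan-2-yl (oxolane numbered O1, C2 = aryl-bearing carbon).

**Step 1**
Reactants: 1 (S)-benzyl glycidyl ether [(2S)-2-[(benzyloxy)methyl]oxirane]
Product: 2 (2S)-1-(benzyloxy)but-3-en-2-ol
Conditions: Me3S+ I− (4 equiv), n-BuLi (3.9 equiv), THF, −10 °C → rt
Reagents that add atoms: trimethylsulfonium iodide, C[S+](C)C.[I-]
Why: The sulfonium methylide opens the epoxide at its CH2 terminus and the oxido-sulfonium salt then eliminates Me2S (ylide-mediated one-carbon homologation of an epoxide to an allylic alcohol), so the stereocentre is never touched.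

**Step 2**
Reactants: 2 (2S)-1-(benzyloxy)but-3-en-2-ol; 3 (Z)-1,4-bis(benzyloxy)but-2-ene (3 equiv)
Product: 4 (2S,3E)-1,5-bis(benzyloxy)pent-3-en-2-ol
Conditions: RuCl2(=CHPh)(PCy3)(H2IMes) (second-generation Grubbs catalyst, 3 mol %), CH2Cl2, 40 °C
Reagents that add atoms: none
Why: Olefin cross-metathesis of a terminal allylic alcohol with an excess of a symmetrical internal alkene gives the E-alkene; the carbinol centre is untouched.

**Step 3**
Reactants: 5 2-(benzyloxy)acetic acid; 6 4-(benzyloxy)-3-methoxybenzyl bromide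
Product: 8 rac-2-(benzyloxy)-3-[4-(benzyloxy)-3-methoxyphenyl]propanoic acid, via dilithium enediolate 7 (not isolated)
Conditions: LiN(i-Pr)2 (2.2 equiv), THF, −78 → 0 °C; 6, −78 °C → rt; 1 M HCl
Reagents that add atoms: none
Why: C-alkylation of a carboxylic acid dianion by a reactive benzylic bromide; the new centre is left racemic because it is planarised in step 5.

**Step 4**
Reactants: 8 rac-2-(benzyloxy)-3-Ar-propanoic acid; 4 (2S,3E)-1,5-bis(benzyloxy)pent-3-en-2-ol
Product: 9 (2R,3E)-1,5-bis(benzyloxy)pent-3-en-2-yl 2-(benzyloxy)-3-Ar-propanoate (1:1 epimers at the acyl C2)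
Conditions: PPh3, DIAD, toluene, −20 °C → rt
Reagents that add atoms: none
Why: Mitsunobu esterification; SN2 displacement at the activated carbinol inverts (S) to (R), and because both allyl termini carry CH2OBn even an SN2′ event gives the same constitution.

**Step 5**
Reactants: 9 (2R,3E)-allyl ester
Product: 12 (2S,3S,4E)-2,6-bis(benzyloxy)-2-(Ar-methyl)-3-[(benzyloxy)methyl]hex-4-enoic acid, via silyl ketene acetal 10 (not isolated), via trimethylsilyl ester 11 (not isolated)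
Conditions: LiN(i-Pr)2 (1.5 equiv), THF, −78 °C; Me3SiCl–Et3N; −78 → 60 °C; 1 M HCl
Reagents that add atoms: none
Why: Chelation-controlled Ireland–Claisen [3,3]-sigmatropic rearrangement: lithium chelation puts OSiMe3 cis to OBn in the ketene acetal, and the chair transition state with the carbinol CH2OBn equatorial relays the (R) C–O centre into the new C2–C3 bond. This sets the benzyloxy-bearing quaternary centre (2S), the neighbouring CH (3S) and the E-alkene in one event.

**Step 6**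
Reactants: 12 hexenoic acid
Product: 13 (2S,3S,4E)-2,6-bis(benzyloxy)-2-(Ar-methyl)-3-[(benzyloxy)methyl]hex-4-en-1-ol
Conditions: LiAlH4, THF, 0 °C → reflux; Fieser work-up
Reagents that add atoms: none
Why: Hydride reduction of the carboxylic acid to the primary alcohol; benzyl ethers, alkene and both stereocentres are inert.

**Step 7**
Reactants: 13 hexenol
Product: 15 (3S,4S)-4-(benzyloxy)-4-(Ar-methyl)-3-[(benzyloxy)methyl]oxolan-2-ol (both anomers), via ozonide 14 (not isolated)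
Conditions: O3, CH2Cl2, −78 °C (Sudan red 7B end point); PPh3, −78 °C → rt
Reagents that add atoms: ozone, [O-][O+]=O
Why: Ozonolysis with reductive work-up cleaves only the alkene at −78 °C; the aldehyde is trapped at once by the primary hydroxyl as the five-ring lactol, and the used-up control centre leaves as benzyloxyacetaldehyde.

**Step 8**
Reactants: 15 lactol
Product: 16 (3S,4S)-4-(benzyloxy)-4-(Ar-methyl)-3-[(benzyloxy)methyl]oxolan-2-one
Conditions: TEMPO (10 mol %), PhI(OAc)2, CH2Cl2, rt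
Reagents that add atoms: none
Why: Oxoammonium oxidation of a lactol to the γ-lactone under non-basic conditions, so the α-centre is not epimerised.

**Step 9**
Reactants: 17 4-bromo-2-methoxyphenol; 4 (2S,3E)-1,5-bis(benzyloxy)pent-3-en-2-ol
Product: 18 1-{[(2R,3E)-1,5-bis(benzyloxy)pent-3-en-2-yl]oxy}-4-bromo-2-methoxybenzene
Conditions: PPh3, DIAD, toluene, 0 °C → rt
Reagents that add atoms: none
Why: Mitsunobu etherification of the phenol with SN2 inversion, (S)-alcohol to (R)-aryl ether.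

**Step 10**
Reactants: 18 aryl bromide; 16 lactone
Product: 20 (3S,4S)-2-(4-{[(2R,3E)-1,5-bis(benzyloxy)pent-3-en-2-yl]oxy}-3-methoxyphenyl)-4-(benzyloxy)-4-(Ar-methyl)-3-[(benzyloxy)methyl]oxolan-2-ol (hemiketal, both anomers), via aryllithium 19 (not isolated)
Conditions: n-BuLi (1.0 equiv), THF, −78 °C, 20 min; 16, −78 °C; aq NH4Cl
Reagents that add atoms: none
Why: Bromine–lithium exchange is faster than any deprotonation at −78 °C, and 1,2-addition of the aryllithium to the lactone stops at the lithium hemiketal alkoxide.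

**Step 11**
Reactants: 20 hemiketal
Product: 21 1-{[(2R,3E)-1,5-bis(benzyloxy)pent-3-en-2-yl]oxy}-2-methoxy-4-Q-benzene
Conditions: Et3SiH (3 equiv), BF3·OEt2 (1.5 equiv), CH2Cl2, −78 → −40 °C
Reagents that add atoms: none
Why: Ionic hydrogenation of the aryl-stabilised cyclic oxocarbenium ion; hydride adds to the face opposite the C3 CH2OBn and C4 benzyl groups, so the aryl group ends cis to both (C2 = R).

**Step 12**
Reactants: 21 sec-allyl aryl ether
Product: 22 2-[(2R,3E)-1,5-bis(benzyloxy)pent-3-en-2-yl]-6-methoxy-4-Q-phenol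
Conditions: PhNEt2 (degassed), 185 °C, sealed tube
Reagents that add atoms: none
Why: Aromatic Claisen [3,3]-sigmatropic rearrangement to the only free ortho position; the suprafacial chair transition state with the carbinol CH2OBn equatorial transfers the (R) C–O centre to the new benzylic C–C centre (R) and gives the E-alkene.

**Step 13**
Reactants: 22 phenol
Product: 23 2-[(2R,3E)-1,5-bis(benzyloxy)pent-3-en-2-yl]-6-methoxy-4-Q-phenyl trifluoromethanesulfonate
Conditions: Tf2O, pyridine, CH2Cl2, −20 → 0 °C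
Reagents that add atoms: trifluoromethanesulfonic anhydride, O=S(=O)(OS(=O)(=O)C(F)(F)F)C(F)(F)F
Why: O-sulfonylation turns the phenol oxygen into the leaving group needed for the later aryl C–O coupling.

**Step 14**
Reactants: 23 aryl triflate
Product: 25 (2R)-3-(benzyloxy)-2-[3-methoxy-5-Q-2-(trifluoromethylsulfonyloxy)phenyl]propanal, via ozonide 24 (not isolated)
Conditions: O3, CH2Cl2, −78 °C (Sudan red 7B end point); PPh3, −78 → 0 °C; quick silica plug, used at once
Reagents that add atoms: ozone, [O-][O+]=O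
Why: Ozonolysis with neutral reductive work-up gives the α-aryl aldehyde without exposure to base, so the (2R) centre survives; the control centre again leaves as benzyloxyacetaldehyde.

**Step 15**
Reactants: 25 aldehyde; 26 1-(benzyloxy)-4-bromo-2-methoxybenzene
Product: 28 (1R,2R)-3-(benzyloxy)-1-Ar-2-[3-methoxy-5-Q-2-(trifluoromethylsulfonyloxy)phenyl]propan-1-ol, via arylmagnesium bromide 27 (not isolated)
Conditions: 26, Mg, THF, 40 °C; then 25, THF, −78 °C; aq NH4Cl
Reagents that add atoms: none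
Why: Felkin–Anh-controlled Grignard addition: the aryl nucleophile attacks anti to the α-aryl group (the same face that 1,3-chelation to the CH2OBn oxygen exposes), which sets the carbinol centre as (1R).

**Step 16**
Reactants: 28 carbinol triflate
Product: 29 (2R,3R)-2-Ar-3-[(benzyloxy)methyl]-7-methoxy-5-Q-2,3-dihydro-1-benzofuran (penta-O-benzyl ether of the target)
Conditions: Pd(OAc)2 (5 mol %), t-BuXPhos (7 mol %), Cs2CO3, toluene, 80 °C
Reagents that add atoms: none
Why: Intramolecular Buchwald–Hartwig-type aryl C–O coupling (oxidative addition of the triflate to zerovalent palladium, alkoxide binding, reductive elimination); the carbinol C–O bond is never broken, so (1R) is retained and becomes C2 of the cis-(2R,3R)-dihydrobenzofuran.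

**Step 17**
Reactants: 29 penta-O-benzyl ether
Product: 30 (3S,4R,5R)-5-[(2R,3R)-2-(4-hydroxy-3-methoxyphenyl)-3-(hydroxymethyl)-7-methoxy-2,3-dihydro-1-benzofuran-5-yl]-3-(4-hydroxy-3-methoxybenzyl)-4-(hydroxymethyl)oxolan-3-ol (CNP0284796.1)
Conditions: H2 (1 atm), Pd(OH)2 on carbon, EtOAc–MeOH, rt, stopped at full debenzylation
Reagents that add atoms: none
Why: Catalytic hydrogenolysis of the five O-benzyl groups under neutral conditions, which should leave the two cyclic benzylic ethers and all five stereocentres intact if stopped promptly.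

**Compound list**
1 | (S)-benzyl glycidyl ether | C(OCc1ccccc1)[C@@H]1CO1 | starting material
2 | (2S)-1-(benzyloxy)but-3-en-2-ol | C(OCc1ccccc1)[C@@H](O)C=C | intermediate
3 | (Z)-1,4-bis(benzyloxy)but-2-ene | C(/C=C\COCc1ccccc1)OCc1ccccc1 | starting material
4 | (2S,3E)-1,5-bis(benzyloxy)pent-3-en-2-ol | C(OCc1ccccc1)[C@@H](O)/C=C/COCc1ccccc1 | intermediate
5 | 2-(benzyloxy)acetic acid | OC(=O)COCc1ccccc1 | starting material
6 | 4-(benzyloxy)-3-methoxybenzyl bromide | COc1cc(CBr)ccc1OCc1ccccc1 | starting material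
7 | dilithium 2-(benzyloxy)ethene-1,1-diolate | [Li+].[Li+].[O-]C([O-])=COCc1ccccc1 | intermediate
8 | rac-2-(benzyloxy)-3-[4-(benzyloxy)-3-methoxyphenyl]propanoic acid | COc1cc(CC(OCc2ccccc2)C(=O)O)ccc1OCc1ccccc1 | intermediate
9 | (2R,3E)-1,5-bis(benzyloxy)pent-3-en-2-yl 2-(benzyloxy)-3-Ar-propanoate (acyl C2 epimers) | COc1cc(CC(OCc2ccccc2)C(=O)O[C@@H](COCc2ccccc2)/C=C/COCc2ccccc2)ccc1OCc1ccccc1 | intermediate
10 | (Z)-trimethylsilyl ketene acetal of 9 (OSiMe3 cis to OBn) | COc1cc(C/C(OCc2ccccc2)=C(/O[Si](C)(C)C)O[C@@H](COCc2ccccc2)/C=C/COCc2ccccc2)ccc1OCc1ccccc1 | intermediate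
11 | trimethylsilyl ester of 12 | COc1cc(C[C@@]([C@@H](/C=C/COCc2ccccc2)COCc2ccccc2)(OCc2ccccc2)C(=O)O[Si](C)(C)C)ccc1OCc1ccccc1 | intermediate
12 | (2S,3S,4E)-2,6-bis(benzyloxy)-2-(Ar-methyl)-3-[(benzyloxy)methyl]hex-4-enoic acid | COc1cc(C[C@@]([C@@H](/C=C/COCc2ccccc2)COCc2ccccc2)(OCc2ccccc2)C(=O)O)ccc1OCc1ccccc1 | intermediate
13 | (2S,3S,4E)-2,6-bis(benzyloxy)-2-(Ar-methyl)-3-[(benzyloxy)methyl]hex-4-en-1-ol | COc1cc(C[C@@]([C@@H](/C=C/COCc2ccccc2)COCc2ccccc2)(OCc2ccccc2)CO)ccc1OCc1ccccc1 | intermediate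
14 | ozonide (1,2,4-trioxolane) of 13, diastereomer mixture at the trioxolane carbons | COc1cc(C[C@@]([C@@H](C2OOC(COCc3ccccc3)O2)COCc2ccccc2)(OCc2ccccc2)CO)ccc1OCc1ccccc1 | intermediate
15 | (3S,4S)-4-(benzyloxy)-4-(Ar-methyl)-3-[(benzyloxy)methyl]oxolan-2-ol (both anomers) | COc1cc(C[C@@]2(OCc3ccccc3)COC(O)[C@H]2COCc2ccccc2)ccc1OCc1ccccc1 | intermediate
16 | (3S,4S)-4-(benzyloxy)-4-(Ar-methyl)-3-[(benzyloxy)methyl]oxolan-2-one | COc1cc(C[C@@]2(OCc3ccccc3)COC(=O)[C@H]2COCc2ccccc2)ccc1OCc1ccccc1 | intermediate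
17 | 4-bromo-2-methoxyphenol | COc1cc(Br)ccc1O | starting material
18 | 1-{[(2R,3E)-1,5-bis(benzyloxy)pent-3-en-2-yl]oxy}-4-bromo-2-methoxybenzene | COc1cc(Br)ccc1O[C@@H](COCc1ccccc1)/C=C/COCc1ccccc1 | intermediate
19 | aryllithium from 18 (Li in place of Br) | COc1cc([Li])ccc1O[C@@H](COCc1ccccc1)/C=C/COCc1ccccc1 | intermediate
20 | (3S,4S)-2-aryl hemiketal: 2-(4-{[(2R,3E)-1,5-bis(benzyloxy)pent-3-en-2-yl]oxy}-3-methoxyphenyl)-4-(benzyloxy)-4-(Ar-methyl)-3-[(benzyloxy)methyl]oxolan-2-ol (both anomers) | COc1cc(C[C@@]2(OCc3ccccc3)COC(O)(c3ccc(O[C@@H](COCc4ccccc4)/C=C/COCc4ccccc4)c(OC)c3)[C@H]2COCc2ccccc2)ccc1OCc1ccccc1 | intermediate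
21 | 1-{[(2R,3E)-1,5-bis(benzyloxy)pent-3-en-2-yl]oxy}-2-methoxy-4-Q-benzene | COc1cc(C[C@@]2(OCc3ccccc3)CO[C@@H](c3ccc(O[C@@H](COCc4ccccc4)/C=C/COCc4ccccc4)c(OC)c3)[C@H]2COCc2ccccc2)ccc1OCc1ccccc1 | intermediate
22 | 2-[(2R,3E)-1,5-bis(benzyloxy)pent-3-en-2-yl]-6-methoxy-4-Q-phenol | COc1cc(C[C@@]2(OCc3ccccc3)CO[C@@H](c3cc([C@H](COCc4ccccc4)/C=C/COCc4ccccc4)c(O)c(OC)c3)[C@H]2COCc2ccccc2)ccc1OCc1ccccc1 | intermediate
23 | trifluoromethanesulfonate of phenol 22 | COc1cc(C[C@@]2(OCc3ccccc3)CO[C@@H](c3cc([C@H](COCc4ccccc4)/C=C/COCc4ccccc4)c(OS(=O)(=O)C(F)(F)F)c(OC)c3)[C@H]2COCc2ccccc2)ccc1OCc1ccccc1 | intermediate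
24 | ozonide (1,2,4-trioxolane) of 23, diastereomer mixture at the trioxolane carbons | COc1cc(C[C@@]2(OCc3ccccc3)CO[C@@H](c3cc([C@H](COCc4ccccc4)C4OOC(COCc5ccccc5)O4)c(OS(=O)(=O)C(F)(F)F)c(OC)c3)[C@H]2COCc2ccccc2)ccc1OCc1ccccc1 | intermediate
25 | (2R)-3-(benzyloxy)-2-[3-methoxy-5-Q-2-(trifluoromethylsulfonyloxy)phenyl]propanal | COc1cc(C[C@@]2(OCc3ccccc3)CO[C@@H](c3cc([C@H](COCc4ccccc4)C=O)c(OS(=O)(=O)C(F)(F)F)c(OC)c3)[C@H]2COCc2ccccc2)ccc1OCc1ccccc1 | intermediate
26 | 1-(benzyloxy)-4-bromo-2-methoxybenzene | COc1cc(Br)ccc1OCc1ccccc1 | starting material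
27 | [4-(benzyloxy)-3-methoxyphenyl]magnesium bromide | COc1cc([Mg]Br)ccc1OCc1ccccc1 | intermediate
28 | (1R,2R)-3-(benzyloxy)-1-Ar-2-[3-methoxy-5-Q-2-(trifluoromethylsulfonyloxy)phenyl]propan-1-ol | COc1cc(C[C@@]2(OCc3ccccc3)CO[C@@H](c3cc([C@H](COCc4ccccc4)[C@H](c4ccc(OCc5ccccc5)c(OC)c4)O)c(OS(=O)(=O)C(F)(F)F)c(OC)c3)[C@H]2COCc2ccccc2)ccc1OCc1ccccc1 | intermediate
29 | (2R,3R)-2-Ar-3-[(benzyloxy)methyl]-7-methoxy-5-Q-2,3-dihydro-1-benzofuran | COc1cc(C[C@@]2(OCc3ccccc3)CO[C@@H](c3cc(OC)c4c(c3)[C@H](COCc3ccccc3)[C@H](c3ccc(OCc5ccccc5)c(OC)c3)O4)[C@H]2COCc2ccccc2)ccc1OCc1ccccc1 | intermediate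
30 | (3S,4R,5R)-5-[(2R,3R)-2-(4-hydroxy-3-methoxyphenyl)-3-(hydroxymethyl)-7-methoxy-2,3-dihydro-1-benzofuran-5-yl]-3-(4-hydroxy-3-methoxybenzyl)-4-(hydroxymethyl)oxolan-3-ol | COc1cc(C[C@@]2(O)CO[C@@H](c3cc(OC)c4c(c3)[C@H](CO)[C@H](c3ccc(O)c(OC)c3)O4)[C@H]2CO)ccc1O | target

**Step count and risks**
Total: 17 steps. Longest linear sequence: 15 steps (steps 1, 2, 4–8 and 10–17; step 3 and step 9 are one-step branches).

Most likely to fail, first: step 16. The triflate is flanked by two ortho substituents, and the secondary benzylic palladium alkoxide can undergo β-hydride elimination to a ketone instead of C–O reductive elimination. The fallback sets out from 28 and returns at 29 by making that ketone on purpose and closing the ring by SN2 at carbon instead of at the arene. Dess–Martin periodinane oxidises 28 to the aryl ketone F1. LiBH(s-Bu)3 at −78 °C reduces it under Felkin–Anh control to the C1-epimeric (1S,2R)-carbinol F2. Et4NOH in dioxane cleaves the aryl triflate to the free phenol F3. An intramolecular Mitsunobu etherification (PPh3, DIAD) then inverts the carbinol carbon and gives 29; its own risk is partial SN1 leakage to the trans isomer.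

Second: step 14. The α-aryl β-benzyloxy aldehyde 25 can epimerise or lose benzyl alcohol, and ozone may attack the electron-rich rings. The fallback sets out from 22 and returns at 28 and never has the aldehyde free. Ozonolysis of the free phenol 22 (O3, CH2Cl2–MeOH, −78 °C; Me2S) gives the cyclic hemiacetal, the 2-hydroxy-2,3-dihydrobenzofuran lactol F4. An excess of Grignard reagent 27 opens it through its magnesium phenoxide and adds in the same Felkin sense to give the phenol carbinol F5. Selective triflation of the phenolic hydroxyl (PhNTf2, K2CO3, acetone) gives 28.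

Third: step 12. The thermal rearrangement is run on a late, heavily functionalised secondary allyl ether, where elimination to a diene or incomplete chirality transfer would be costly; the same ether must also survive BF3·OEt2 in step 11. The fallback sets out from 18 and returns at 22 by rearranging before the fragments are joined. Heating 18 in PhNEt2 at 180 °C gives the bromophenol F6. Silylation (t-BuMe2SiCl, imidazole, DMF) gives the silyl ether F7. Bromine–lithium exchange with n-BuLi at −78 °C gives the aryllithium F8, which adds to lactone 16 to give the hemiketal F9. Et3SiH/BF3·OEt2 at −78 °C gives the silyl-protected oxolane F10, and Bu4NF in THF returns phenol 22.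

**Further compounds**
F1 | step 16 | (2R)-3-(benzyloxy)-1-Ar-2-[3-methoxy-5-Q-2-(trifluoromethylsulfonyloxy)phenyl]propan-1-one | COc1cc(C[C@@]2(OCc3ccccc3)CO[C@@H](c3cc([C@H](COCc4ccccc4)C(=O)c4ccc(OCc5ccccc5)c(OC)c4)c(OS(=O)(=O)C(F)(F)F)c(OC)c3)[C@H]2COCc2ccccc2)ccc1OCc1ccccc1
F2 | step 16 | (1S,2R)-3-(benzyloxy)-1-Ar-2-[3-methoxy-5-Q-2-(trifluoromethylsulfonyloxy)phenyl]propan-1-ol | COc1cc(C[C@@]2(OCc3ccccc3)CO[C@@H](c3cc([C@H](COCc4ccccc4)[C@@H](c4ccc(OCc5ccccc5)c(OC)c4)O)c(OS(=O)(=O)C(F)(F)F)c(OC)c3)[C@H]2COCc2ccccc2)ccc1OCc1ccccc1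
F3 | step 16 | (1S,2R)-3-(benzyloxy)-1-Ar-2-(2-hydroxy-3-methoxy-5-Q-phenyl)propan-1-ol | COc1cc(C[C@@]2(OCc3ccccc3)CO[C@@H](c3cc([C@H](COCc4ccccc4)[C@@H](c4ccc(OCc5ccccc5)c(OC)c4)O)c(O)c(OC)c3)[C@H]2COCc2ccccc2)ccc1OCc1ccccc1
F4 | step 14 | (3R)-3-[(benzyloxy)methyl]-7-methoxy-5-Q-2,3-dihydro-1-benzofuran-2-ol (both anomers) | COc1cc(C[C@@]2(OCc3ccccc3)CO[C@@H](c3cc(OC)c4c(c3)[C@H](COCc3ccccc3)C(O)O4)[C@H]2COCc2ccccc2)ccc1OCc1ccccc1
F5 | step 14 | (1R,2R)-3-(benzyloxy)-1-Ar-2-(2-hydroxy-3-methoxy-5-Q-phenyl)propan-1-ol | COc1cc(C[C@@]2(OCc3ccccc3)CO[C@@H](c3cc([C@H](COCc4ccccc4)[C@H](c4ccc(OCc5ccccc5)c(OC)c4)O)c(O)c(OC)c3)[C@H]2COCc2ccccc2)ccc1OCc1ccccc1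
F6 | step 12 | 2-[(2R,3E)-1,5-bis(benzyloxy)pent-3-en-2-yl]-4-bromo-6-methoxyphenol | COc1cc(Br)cc([C@H](COCc2ccccc2)/C=C/COCc2ccccc2)c1O
F7 | step 12 | tert-butyldimethylsilyl ether of F6 | COc1cc(Br)cc([C@H](COCc2ccccc2)/C=C/COCc2ccccc2)c1O[Si](C)(C)C(C)(C)C
F8 | step 12 | aryllithium from F7 (Li in place of Br) | COc1cc([Li])cc([C@H](COCc2ccccc2)/C=C/COCc2ccccc2)c1O[Si](C)(C)C(C)(C)C
F9 | step 12 | (3S,4S)-hemiketal from F8 and 16 (both anomers) | COc1cc(C[C@@]2(OCc3ccccc3)COC(O)(c3cc([C@H](COCc4ccccc4)/C=C/COCc4ccccc4)c(O[Si](C)(C)C(C)(C)C)c(OC)c3)[C@H]2COCc2ccccc2)ccc1OCc1ccccc1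
F10 | step 12 | tert-butyldimethylsilyl ether of phenol 22 | COc1cc(C[C@@]2(OCc3ccccc3)CO[C@@H](c3cc([C@H](COCc4ccccc4)/C=C/COCc4ccccc4)c(O[Si](C)(C)C(C)(C)C)c(OC)c3)[C@H]2COCc2ccccc2)ccc1OCc1ccccc1
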